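**Assumption (one line):** with lignan locants, the SMILES is read as 7R,8S,7'S,8'S on the cis-fused furofuran (guaiacyl ring exo, ether-bearing syringyl ring endo) and 7''R,8''R (threo) in the arylglycerol arm.

## Retrosynthetic overview

1. Last operations: both phenols are freed from allyl ethers, and the 1,3-diol comes from reductive cleavage of an Evans imide.
2. Key bond C7''–C8'': intermolecular boron aldol between the furofuran-bearing N-(aryloxyacetyl)oxazolidinone 26 and aldehyde 27, which sets 7''R,8''R.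
3. Furofuran: ring A (C7–O–C9') and ring B (C7'–O–C9) are closed by O-alkylation of the two benzylic alkoxides on primary mesylates, so C7 and C7' keep the configurations set earlier.
4. C8'–C7' comes from an anti aldol of the enolate of lactone 11 with aldehyde 13 (gives the endo aryl); C7–C8 comes from an Evans syn aldol of succinate imide 6 with aldehyde 2 (gives the exo aryl).
5. Ring order: a temporary γ-butyrolactone (made in step 6, opened in step 10), then rings A and B of the furofuran together in step 12.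

Abbreviations: TBS = tert-butyldimethylsilyl; Ms = methanesulfonyl; ArG = 4-(allyloxy)-3-methoxyphenyl; ArS = 4-{2-[(tert-butyldimethylsilyl)oxy]ethoxy}-3,5-dimethoxyphenyl; FF = (1S,3aS,4R,6aS)-4-[4-(allyloxy)-3-methoxyphenyl]tetrahydro-1H,3H-furo[3,4-c]furan-1-yl (C1 = C7', C4 = C7).

## Route

Step 1
Reactants: 1 vanillin
Product: 2 4-(allyloxy)-3-methoxybenzaldehyde
Conditions: allyl bromide, K2CO3, DMF, 60 °C
Reagents that add atoms: allyl bromide, C=CCBr
Why: Williamson ether synthesis on the phenoxide; the allyl ether survives all later base, hydride, fluoride and boron steps and is removed at the very end without acid or hydrogen.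

Step 2
Reactants: 3 4-(tert-butoxy)-4-oxobutanoic acid; 4 (R)-4-benzyl-1,3-oxazolidin-2-one
Product: 6 tert-butyl 4-[(4R)-4-benzyl-2-oxo-1,3-oxazolidin-3-yl]-4-oxobutanoate, via mixed pivalic anhydride 5 (not isolated)
Conditions: t-BuCOCl, Et3N, THF, −20 °C; then LiCl, 4, −20 °C to rt
Reagents that add atoms: none
Why: N-acylation of the oxazolidinone through a mixed anhydride, which is attacked at the less hindered succinyl carbonyl.

Step 3
Reactants: 6 tert-butyl 4-[(4R)-4-benzyl-2-oxo-1,3-oxazolidin-3-yl]-4-oxobutanoate; 2 4-(allyloxy)-3-methoxybenzaldehyde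
Product: 8 tert-butyl (3R,4R)-4-[4-(allyloxy)-3-methoxyphenyl]-3-{[(4R)-4-benzyl-2-oxo-1,3-oxazolidin-3-yl]carbonyl}-4-hydroxybutanoate, via dibutylboron Z-enolate 7 (not isolated)
Conditions: Bu2BOTf, i-Pr2NEt, CH2Cl2, 0 °C; 2, −78 to 0 °C; then pH 7 buffer, MeOH, H2O2, 0 °C
Reagents that add atoms: none
Why: Evans syn aldol through a Zimmerman–Traxler chair on the enolate face opposite the (R)-benzyl group sets C8 and C7 (final 8S,7R; the syn relation becomes the exo aryl), and the tert-butyl ester prevents lactonization of the aldolate.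

Step 4
Reactants: 8 (the syn aldol adduct)
Product: 9 tert-butyl (3R,4R)-4-[4-(allyloxy)-3-methoxyphenyl]-3-{[(4R)-4-benzyl-2-oxo-1,3-oxazolidin-3-yl]carbonyl}-4-[(tert-butyldimethylsilyl)oxy]butanoate
Conditions: TBSOTf, 2,6-lutidine, CH2Cl2, −78 to −20 °C
Reagents that add atoms: tert-butyldimethylsilyl trifluoromethanesulfonate, CC(C)(C)[Si](C)(C)OS(=O)(=O)C(F)(F)F
Why: O-silylation masks the benzylic C7 hydroxyl as a fluoride-labile latent nucleophile; no stereocentre is touched.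

Step 5
Reactants: 9 (the silylated imide)
Product: 10 tert-butyl (3S,4R)-4-[4-(allyloxy)-3-methoxyphenyl]-4-[(tert-butyldimethylsilyl)oxy]-3-(hydroxymethyl)butanoate
Conditions: LiBH4, MeOH (1.5 equiv), THF, 0 °C
Reagents that add atoms: none
Why: chemoselective reductive cleavage of the imide (the tert-butyl ester is far slower) gives the C9 alcohol and returns the auxiliary; the descriptor at C8 changes from R to S only through CIP priorities.

Step 6
Reactants: 10 (the hydroxy tert-butyl ester)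
Product: 11 (4S)-4-{(R)-[4-(allyloxy)-3-methoxyphenyl][(tert-butyldimethylsilyl)oxy]methyl}oxolan-2-one
Conditions: pyridinium p-toluenesulfonate (0.2 equiv), toluene, 70 °C
Reagents that add atoms: none
Why: acid-catalysed lactonization (intramolecular transesterification, 5-exo-trig) driven by loss of tert-butanol; the weak acid leaves the benzylic silyl ether and both stereocentres intact.

Step 7
Reactants: 12 syringaldehyde
Product: 13 4-{2-[(tert-butyldimethylsilyl)oxy]ethoxy}-3,5-dimethoxybenzaldehyde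
Conditions: BrCH2CH2OTBS, K2CO3, DMF, 70 °C
Reagents that add atoms: (2-bromoethoxy)(tert-butyl)dimethylsilane, BrCCO[Si](C)(C)C(C)(C)C
Why: Williamson ether synthesis; the O–CH2–CH2–O unit is a masked aryloxyacetic acid, so this phenol never has to be freed again.

Step 8
Reactants: 11 (the lactone); 13 4-{2-[(tert-butyldimethylsilyl)oxy]ethoxy}-3,5-dimethoxybenzaldehyde
Product: 15 (3R,4S)-4-{(R)-[4-(allyloxy)-3-methoxyphenyl][(tert-butyldimethylsilyl)oxy]methyl}-3-{(S)-[4-{2-[(tert-butyldimethylsilyl)oxy]ethoxy}-3,5-dimethoxyphenyl](hydroxy)methyl}oxolan-2-one, via lithium lactone enolate 14 (not isolated)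
Conditions: LiN(i-Pr)2 (1.1 equiv), THF, −78 °C; 13, −78 °C, 30 min; AcOH quench at −78 °C
Reagents that add atoms: none
Why: lactone-enolate aldol in which the aldehyde adds anti to the bulky C4 substituent (3,4-trans, sets C8') and the ring-locked E-enolate reacts through a closed Zimmerman–Traxler chair to give the anti (7'S) carbinol that later becomes the endo aryl; the minor syn epimer is removed by chromatography.

Step 9
Reactants: 15 (the anti aldol lactone)
Product: 16 (3R,4S)-4-{(R)-[4-(allyloxy)-3-methoxyphenyl][(tert-butyldimethylsilyl)oxy]methyl}-3-{(S)-[4-{2-[(tert-butyldimethylsilyl)oxy]ethoxy}-3,5-dimethoxyphenyl][(tert-butyldimethylsilyl)oxy]methyl}oxolan-2-one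
Conditions: TBSOTf, 2,6-lutidine, CH2Cl2, −78 to 0 °C
Reagents that add atoms: tert-butyldimethylsilyl trifluoromethanesulfonate, CC(C)(C)[Si](C)(C)OS(=O)(=O)C(F)(F)F
Why: O-silylation blocks retro-aldol and stores the C7' oxygen as the second latent nucleophile.

Step 10
Reactants: 16 (the bis-silylated lactone)
Product: 17 (2S,3S)-2-{(R)-[4-(allyloxy)-3-methoxyphenyl][(tert-butyldimethylsilyl)oxy]methyl}-3-{(S)-[4-{2-[(tert-butyldimethylsilyl)oxy]ethoxy}-3,5-dimethoxyphenyl][(tert-butyldimethylsilyl)oxy]methyl}butane-1,4-diol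
Conditions: LiBH4, THF, 0 °C to rt
Reagents that add atoms: none
Why: hydride reduction of the lactone opens the temporary ring to the C9/C9' diol; borate alkoxides do not promote silyl migration and no stereocentre is touched.

Step 11
Reactants: 17 (the 1,4-diol)
Product: 18 (2S,3S)-2-{(R)-[4-(allyloxy)-3-methoxyphenyl][(tert-butyldimethylsilyl)oxy]methyl}-3-{(S)-[4-{2-[(tert-butyldimethylsilyl)oxy]ethoxy}-3,5-dimethoxyphenyl][(tert-butyldimethylsilyl)oxy]methyl}butane-1,4-diyl dimethanesulfonate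
Conditions: MsCl, Et3N, CH2Cl2, 0 °C
Reagents that add atoms: methanesulfonyl chloride, CS(=O)(=O)Cl
Why: sulfonylation turns both primary carbons (C9, C9') into electrophiles while every benzylic oxygen is still silylated.

Step 12
Reactants: 18 (the bis-mesylate)
Product: 21 2-{4-[(1S,3aS,4R,6aS)-4-[4-(allyloxy)-3-methoxyphenyl]tetrahydro-1H,3H-furo[3,4-c]furan-1-yl]-2,6-dimethoxyphenoxy}ethan-1-ol, via desilylated triol bis-mesylate 19 (not isolated), via monocyclic tetrahydrofuran mesylate 20 (not isolated)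
Conditions: Bu4NF (5 equiv), THF, 0 to 40 °C
Reagents that add atoms: none
Why: fluoride desilylation releases the two benzylic alkoxides, which close rings A and B by intramolecular Williamson etherification (5-exo-tet SN2 at the primary carbons), so C7 and C7' are retained (guaiacyl exo, syringyl endo); no phenoxide and no acid are present to epimerize the benzylic ethers.

Step 13
Reactants: 21 (the furofuran alcohol)
Product: 23 {4-[(1S,3aS,4R,6aS)-4-[4-(allyloxy)-3-methoxyphenyl]tetrahydro-1H,3H-furo[3,4-c]furan-1-yl]-2,6-dimethoxyphenoxy}acetic acid, via aryloxyacetaldehyde 22 (not isolated)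
Conditions: TEMPO (0.2 equiv), PhI(OAc)2 (2.5 equiv), MeCN/H2O (1:1), rt
Reagents that add atoms: water, O
Why: oxoammonium-mediated oxidation of the primary alcohol through the aldehyde hydrate to the acid; it spares the allyl ether and the benzylic ethers.

Step 14
Reactants: 23 (the aryloxyacetic acid); 24 (S)-4-benzyl-1,3-oxazolidin-2-one
Product: 26 (4S)-4-benzyl-3-({4-[(1S,3aS,4R,6aS)-4-[4-(allyloxy)-3-methoxyphenyl]tetrahydro-1H,3H-furo[3,4-c]furan-1-yl]-2,6-dimethoxyphenoxy}acetyl)-1,3-oxazolidin-2-one, via mixed pivalic anhydride 25 (not isolated)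
Conditions: t-BuCOCl, Et3N, THF, −20 °C; then LiCl, 24, −20 °C to rt
Reagents that add atoms: none
Why: N-acylation through the mixed anhydride under buffered base, so the free aryloxyacetic acid is never concentrated next to the furofuran.

Step 15
Reactants: 12 syringaldehyde
Product: 27 4-(allyloxy)-3,5-dimethoxybenzaldehyde
Conditions: allyl bromide, K2CO3, DMF, 60 °C
Reagents that add atoms: allyl bromide, C=CCBr
Why: Williamson ether synthesis giving the aldehyde partner with the same end-game protecting group as the guaiacyl ring.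

Step 16
Reactants: 26 (the aryloxyacetyl imide); 27 4-(allyloxy)-3,5-dimethoxybenzaldehyde
Product: 29 (4S)-4-benzyl-3-[(2S,3R)-3-[4-(allyloxy)-3,5-dimethoxyphenyl]-2-{4-[(1S,3aS,4R,6aS)-4-[4-(allyloxy)-3-methoxyphenyl]tetrahydro-1H,3H-furo[3,4-c]furan-1-yl]-2,6-dimethoxyphenoxy}-3-hydroxypropanoyl]-1,3-oxazolidin-2-one, via dibutylboron Z-enolate 28 (not isolated)
Conditions: Bu2BOTf (1.2 equiv), i-Pr2NEt (1.5 equiv), CH2Cl2, −78 to 0 °C; 27, −78 to 0 °C; then pH 7 buffer, MeOH, H2O2, 0 °C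
Reagents that add atoms: none
Why: Evans syn aldol of the glycolate-type Z-boron enolate through a Zimmerman–Traxler chair on the face opposite the (S)-benzyl group forges C7''–C8'', joins the two fragments and gives the 2,3-syn adduct (2S,3R), which is 8''R,7''R (threo) after step 17; the excess amine keeps free boron triflate away from the furofuran.

Step 17
Reactants: 29 (the syn aldol imide)
Product: 30 (1R,2R)-1-[4-(allyloxy)-3,5-dimethoxyphenyl]-2-{4-[(1S,3aS,4R,6aS)-4-[4-(allyloxy)-3-methoxyphenyl]tetrahydro-1H,3H-furo[3,4-c]furan-1-yl]-2,6-dimethoxyphenoxy}propane-1,3-diol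
Conditions: LiBH4, H2O (1 equiv), THF, 0 °C
Reagents that add atoms: none
Why: reductive cleavage of the imide gives the C9'' alcohol and returns the auxiliary; C8'' changes from S to R only through CIP priorities.

Step 18
Reactants: 30 (the bis-allyl ether)
Product: 31 4-[(1R,2R)-1,3-dihydroxy-2-{4-[(1S,3aS,4R,6aS)-4-(4-hydroxy-3-methoxyphenyl)tetrahydro-1H,3H-furo[3,4-c]furan-1-yl]-2,6-dimethoxyphenoxy}propyl]-2,6-dimethoxyphenol
Conditions: Pd(PPh3)4 (10 mol %), morpholine, THF, rt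
Reagents that add atoms: none
Why: Tsuji–Trost deallylation (zerovalent palladium ionizes both aryl allyl ethers and morpholine traps the allyl group) frees the two phenols under neutral conditions that touch neither the benzylic ethers nor the benzylic alcohol.

## Compound list

1 | vanillin (4-hydroxy-3-methoxybenzaldehyde) | COc1cc(C=O)ccc1O | starting material
2 | 4-(allyloxy)-3-methoxybenzaldehyde | COc1cc(C=O)ccc1OCC=C | intermediate
3 | 4-(tert-butoxy)-4-oxobutanoic acid (mono-tert-butyl succinate) | CC(C)(C)OC(=O)CCC(=O)O | starting material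
4 | (R)-4-benzyl-1,3-oxazolidin-2-one | O=C1N[C@H](Cc2ccccc2)CO1 | starting material
5 | 4-(tert-butoxy)-4-oxobutanoic pivalic anhydride | CC(C)(C)OC(=O)CCC(=O)OC(=O)C(C)(C)C | intermediate (not isolated)
6 | tert-butyl 4-[(4R)-4-benzyl-2-oxo-1,3-oxazolidin-3-yl]-4-oxobutanoate | CC(C)(C)OC(=O)CCC(=O)N1[C@H](Cc2ccccc2)COC1=O | intermediate
7 | dibutylboron (Z)-enolate of 6 | CCCCB(CCCC)O/C(=C\CC(=O)OC(C)(C)C)N1[C@H](Cc2ccccc2)COC1=O | intermediate (not isolated)
8 | tert-butyl (3R,4R)-4-ArG-3-{[(4R)-4-benzyl-2-oxo-1,3-oxazolidin-3-yl]carbonyl}-4-hydroxybutanoate | O=C(N1[C@H](Cc2ccccc2)COC1=O)[C@H](CC(=O)OC(C)(C)C)[C@@H](O)c1ccc(OCC=C)c(OC)c1 | intermediate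
9 | tert-butyl (3R,4R)-4-ArG-3-{[(4R)-4-benzyl-2-oxo-1,3-oxazolidin-3-yl]carbonyl}-4-(TBS-oxy)butanoate | O=C(N1[C@H](Cc2ccccc2)COC1=O)[C@H](CC(=O)OC(C)(C)C)[C@@H](O[Si](C)(C)C(C)(C)C)c1ccc(OCC=C)c(OC)c1 | intermediate
10 | tert-butyl (3S,4R)-4-ArG-4-(TBS-oxy)-3-(hydroxymethyl)butanoate | OC[C@H](CC(=O)OC(C)(C)C)[C@@H](O[Si](C)(C)C(C)(C)C)c1ccc(OCC=C)c(OC)c1 | intermediate
11 | (4S)-4-[(R)-ArG(TBS-oxy)methyl]oxolan-2-one | O=C1C[C@@H](CO1)[C@@H](O[Si](C)(C)C(C)(C)C)c1ccc(OCC=C)c(OC)c1 | intermediate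
12 | syringaldehyde (4-hydroxy-3,5-dimethoxybenzaldehyde) | COc1cc(C=O)cc(OC)c1O | starting material
13 | 4-{2-[(tert-butyldimethylsilyl)oxy]ethoxy}-3,5-dimethoxybenzaldehyde | COc1cc(C=O)cc(OC)c1OCCO[Si](C)(C)C(C)(C)C | intermediate
14 | lithium enolate of lactone 11 | [Li]OC1=C[C@@H](CO1)[C@@H](O[Si](C)(C)C(C)(C)C)c1ccc(OCC=C)c(OC)c1 | intermediate (not isolated)
15 | (3R,4S)-4-[(R)-ArG(TBS-oxy)methyl]-3-[(S)-ArS(hydroxy)methyl]oxolan-2-one | O=C1[C@@H]([C@H](O)c2cc(OC)c(OCCO[Si](C)(C)C(C)(C)C)c(OC)c2)[C@@H](CO1)[C@@H](O[Si](C)(C)C(C)(C)C)c1ccc(OCC=C)c(OC)c1 | intermediate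
16 | (3R,4S)-4-[(R)-ArG(TBS-oxy)methyl]-3-[(S)-ArS(TBS-oxy)methyl]oxolan-2-one | O=C1[C@@H]([C@H](O[Si](C)(C)C(C)(C)C)c2cc(OC)c(OCCO[Si](C)(C)C(C)(C)C)c(OC)c2)[C@@H](CO1)[C@@H](O[Si](C)(C)C(C)(C)C)c1ccc(OCC=C)c(OC)c1 | intermediate
17 | (2S,3S)-2-[(R)-ArG(TBS-oxy)methyl]-3-[(S)-ArS(TBS-oxy)methyl]butane-1,4-diol | OC[C@@H]([C@H](O[Si](C)(C)C(C)(C)C)c1cc(OC)c(OCCO[Si](C)(C)C(C)(C)C)c(OC)c1)[C@@H](CO)[C@@H](O[Si](C)(C)C(C)(C)C)c1ccc(OCC=C)c(OC)c1 | intermediate
18 | (2S,3S)-2-[(R)-ArG(TBS-oxy)methyl]-3-[(S)-ArS(TBS-oxy)methyl]butane-1,4-diyl dimethanesulfonate | CS(=O)(=O)OC[C@@H]([C@H](O[Si](C)(C)C(C)(C)C)c1cc(OC)c(OCCO[Si](C)(C)C(C)(C)C)c(OC)c1)[C@@H](COS(C)(=O)=O)[C@@H](O[Si](C)(C)C(C)(C)C)c1ccc(OCC=C)c(OC)c1 | intermediate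
19 | (2S,3S)-2-[(R)-ArG(hydroxy)methyl]-3-{(S)-hydroxy[4-(2-hydroxyethoxy)-3,5-dimethoxyphenyl]methyl}butane-1,4-diyl dimethanesulfonate | CS(=O)(=O)OC[C@@H]([C@H](O)c1cc(OC)c(OCCO)c(OC)c1)[C@@H](COS(C)(=O)=O)[C@@H](O)c1ccc(OCC=C)c(OC)c1 | intermediate (not isolated)
20 | {(2R,3S,4S)-2-ArG-4-{(S)-hydroxy[4-(2-hydroxyethoxy)-3,5-dimethoxyphenyl]methyl}oxolan-3-yl}methyl methanesulfonate (ring A closed) | C=CCOc1ccc([C@@H]2OC[C@@H]([C@H](O)c3cc(OC)c(OCCO)c(OC)c3)[C@H]2COS(C)(=O)=O)cc1OC | intermediate (not isolated)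
21 | 2-(4-FF-2,6-dimethoxyphenoxy)ethan-1-ol | C=CCOc1ccc([C@@H]2OC[C@@H]3[C@H]2CO[C@@H]3c2cc(OC)c(OCCO)c(OC)c2)cc1OC | intermediate
22 | (4-FF-2,6-dimethoxyphenoxy)acetaldehyde | C=CCOc1ccc([C@@H]2OC[C@@H]3[C@H]2CO[C@@H]3c2cc(OC)c(OCC=O)c(OC)c2)cc1OC | intermediate (not isolated)
23 | (4-FF-2,6-dimethoxyphenoxy)acetic acid | C=CCOc1ccc([C@@H]2OC[C@@H]3[C@H]2CO[C@@H]3c2cc(OC)c(OCC(=O)O)c(OC)c2)cc1OC | intermediate
24 | (S)-4-benzyl-1,3-oxazolidin-2-one | O=C1N[C@@H](Cc2ccccc2)CO1 | starting material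
25 | (4-FF-2,6-dimethoxyphenoxy)acetic pivalic anhydride | C=CCOc1ccc([C@@H]2OC[C@@H]3[C@H]2CO[C@@H]3c2cc(OC)c(OCC(=O)OC(=O)C(C)(C)C)c(OC)c2)cc1OC | intermediate (not isolated)
26 | (4S)-4-benzyl-3-[(4-FF-2,6-dimethoxyphenoxy)acetyl]-1,3-oxazolidin-2-one | C=CCOc1ccc([C@@H]2OC[C@@H]3[C@H]2CO[C@@H]3c2cc(OC)c(OCC(=O)N3[C@@H](Cc4ccccc4)COC3=O)c(OC)c2)cc1OC | intermediate
27 | 4-(allyloxy)-3,5-dimethoxybenzaldehyde | COc1cc(C=O)cc(OC)c1OCC=C | intermediate
28 | dibutylboron (Z)-enolate of 26 | C=CCOc1ccc([C@@H]2OC[C@@H]3[C@H]2CO[C@@H]3c2cc(OC)c(O/C=C(\OB(CCCC)CCCC)N3[C@@H](Cc4ccccc4)COC3=O)c(OC)c2)cc1OC | intermediate (not isolated)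
29 | (4S)-4-benzyl-3-[(2S,3R)-3-[4-(allyloxy)-3,5-dimethoxyphenyl]-2-(4-FF-2,6-dimethoxyphenoxy)-3-hydroxypropanoyl]-1,3-oxazolidin-2-one | C=CCOc1ccc([C@@H]2OC[C@@H]3[C@H]2CO[C@@H]3c2cc(OC)c(O[C@H](C(=O)N3[C@@H](Cc4ccccc4)COC3=O)[C@H](O)c3cc(OC)c(OCC=C)c(OC)c3)c(OC)c2)cc1OC | intermediate
30 | (1R,2R)-1-[4-(allyloxy)-3,5-dimethoxyphenyl]-2-(4-FF-2,6-dimethoxyphenoxy)propane-1,3-diol | C=CCOc1ccc([C@@H]2OC[C@@H]3[C@H]2CO[C@@H]3c2cc(OC)c(O[C@H](CO)[C@H](O)c3cc(OC)c(OCC=C)c(OC)c3)c(OC)c2)cc1OC | intermediate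
31 | 4-[(1R,2R)-1,3-dihydroxy-2-{4-[(1S,3aS,4R,6aS)-4-(4-hydroxy-3-methoxyphenyl)tetrahydro-1H,3H-furo[3,4-c]furan-1-yl]-2,6-dimethoxyphenoxy}propyl]-2,6-dimethoxyphenol (CNP0317965.1) | COc1cc([C@@H]2OC[C@@H]3[C@H]2CO[C@@H]3c2cc(OC)c(O[C@H](CO)[C@H](O)c3cc(OC)c(O)c(OC)c3)c(OC)c2)ccc1O | target

## Step count and risks

Total steps: 18. Longest linear sequence: 15 steps (1, 3–6, 8–14, 16–18, from vanillin to 31).

Steps most likely to fail:

**Step 8 (lactone aldol).** The 3,4-trans outcome is secure, but the anti:syn ratio at the C7' carbinol from a lithium lactone enolate may be only moderate. Fallback: set out from 11 and run step 8 without regard to the carbinol ratio, which gives 15 mixed with its C7' epimer, the (R)-carbinol lactone F1. Oxidise the mixture with Dess–Martin periodinane and NaHCO3 in CH2Cl2 to the single trans β-keto lactone F2. Reduce F2 by transfer hydrogenation with RuCl[(S,S)-TsDPEN](p-cymene) in HCO2H/Et3N, so that the (S)-carbinol is set by the catalyst and not by the aldol transition state. This comes back to the route at 15.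

**Step 12 (double ring closure).** Fluoride may attack the primary mesylates, or the second closure that places the aryl group endo may be slow. Fallback: set out from 17 and oxidise both primary alcohols with Dess–Martin periodinane to the dialdehyde F3, kept cold and used at once. Bu4NF/AcOH in THF removes the three silyl groups, and the two benzylic hydroxyls add to the aldehydes to give the bicyclic bis-lactol F4. Et3SiH with BF3·OEt2 in CH2Cl2 at −78 °C then reduces both lactol carbons (C9 and C9', which are not stereogenic in the product). This is a reductive etherification in place of the Williamson closure and comes back to the route at 21.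

**Step 16 (key Evans aldol).** The hindered 2,6-dimethoxyaryloxy enolate may react sluggishly, or the boron triflate may erode the endo benzylic ether. Fallback: set out from 23 and esterify with MeI/K2CO3 in DMF to the methyl ester F5. Treat F5 with LiN(SiMe3)2 in THF at −78 °C and aldehyde 27 to get the unselective aldol adduct F6. Oxidise F6 with Dess–Martin periodinane to the β-keto ester F7, whose C8'' epimers interconvert. Transfer hydrogenation with RuCl[(S,S)-TsDPEN](p-cymene) in HCO2H/Et3N under dynamic kinetic resolution is expected to give the syn (2S,3R) hydroxy ester F8. LiBH4 in THF then reduces the ester, and the route is rejoined at 30.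

## Further compounds

F1 | step 8 | (3R,4S)-4-[(R)-ArG(TBS-oxy)methyl]-3-[(R)-ArS(hydroxy)methyl]oxolan-2-one (C7' epimer of 15) | O=C1[C@@H]([C@@H](O)c2cc(OC)c(OCCO[Si](C)(C)C(C)(C)C)c(OC)c2)[C@@H](CO1)[C@@H](O[Si](C)(C)C(C)(C)C)c1ccc(OCC=C)c(OC)c1
F2 | step 8 | (3R,4S)-4-[(R)-ArG(TBS-oxy)methyl]-3-(4-{2-[(tert-butyldimethylsilyl)oxy]ethoxy}-3,5-dimethoxybenzoyl)oxolan-2-one | O=C1[C@@H](C(=O)c2cc(OC)c(OCCO[Si](C)(C)C(C)(C)C)c(OC)c2)[C@@H](CO1)[C@@H](O[Si](C)(C)C(C)(C)C)c1ccc(OCC=C)c(OC)c1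
F3 | step 12 | (2R,3R)-2-[(R)-ArG(TBS-oxy)methyl]-3-[(S)-ArS(TBS-oxy)methyl]butanedial | O=C[C@@H]([C@H](O[Si](C)(C)C(C)(C)C)c1cc(OC)c(OCCO[Si](C)(C)C(C)(C)C)c(OC)c1)[C@@H](C=O)[C@@H](O[Si](C)(C)C(C)(C)C)c1ccc(OCC=C)c(OC)c1
F4 | step 12 | 3,6-dihydroxy derivative of the furofuran core of 21 (bis-lactol, anomer mixture; benzylic and ring-fusion centres as in 21) | C=CCOc1ccc([C@@H]2OC(O)[C@@H]3[C@H]2C(O)O[C@@H]3c2cc(OC)c(OCCO)c(OC)c2)cc1OC
F5 | step 16 | methyl (4-FF-2,6-dimethoxyphenoxy)acetate | C=CCOc1ccc([C@@H]2OC[C@@H]3[C@H]2CO[C@@H]3c2cc(OC)c(OCC(=O)OC)c(OC)c2)cc1OC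
F6 | step 16 | methyl 3-[4-(allyloxy)-3,5-dimethoxyphenyl]-2-(4-FF-2,6-dimethoxyphenoxy)-3-hydroxypropanoate (mixture at C2 and C3) | C=CCOc1ccc([C@@H]2OC[C@@H]3[C@H]2CO[C@@H]3c2cc(OC)c(OC(C(=O)OC)C(O)c3cc(OC)c(OCC=C)c(OC)c3)c(OC)c2)cc1OC
F7 | step 16 | methyl 3-[4-(allyloxy)-3,5-dimethoxyphenyl]-2-(4-FF-2,6-dimethoxyphenoxy)-3-oxopropanoate (C2 epimers) | C=CCOc1ccc([C@@H]2OC[C@@H]3[C@H]2CO[C@@H]3c2cc(OC)c(OC(C(=O)OC)C(=O)c3cc(OC)c(OCC=C)c(OC)c3)c(OC)c2)cc1OC
F8 | step 16 | methyl (2S,3R)-3-[4-(allyloxy)-3,5-dimethoxyphenyl]-2-(4-FF-2,6-dimethoxyphenoxy)-3-hydroxypropanoate | C=CCOc1ccc([C@@H]2OC[C@@H]3[C@H]2CO[C@@H]3c2cc(OC)c(O[C@H](C(=O)OC)[C@H](O)c3cc(OC)c(OCC=C)c(OC)c3)c(OC)c2)cc1OC
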